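**Retrosynthetic overview**

1. Target 22 ⇐ MOM ether 21 ⇐ all-trans dione 16, by one dehydrogenation through bis-silyl dienol ether 18. Ring B stays a dihydroresorcinol until the end, so no prenyl group is ever put onto a phenol.
2. Feature: in ring B (C1' on benzofuran C2), C4'–C5'(O)–C6'(prenyl) is the skeleton of 6-methylhept-5-en-2-one 14, and C1'–C2'(prenyl)–C3'(O) is an α-prenyl acrylate with the benzofuran on its β-carbon (13). 16 ⇐ 13 + 14 by Michael addition (C1'–C6') then Claisen closure (C3'–C4').
3. 13 ⇐ aldehyde 10 + prenylated phosphonoacetate 12 (Horner–Wadsworth–Emmons); 12 ⇐ trimethyl phosphonoacetate 11 + prenyl bromide 2.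
4. 10 ⇐ 2,4-dihydroxybenzaldehyde 1: C3 prenylation, 4-O-MOM, bromoacetate annulation to benzofuran ester 8, reduction, reoxidation.
5. Ring order: ring A (benzenoid ring of the benzofuran) is bought in 1; the furan ring forms in step 3; ring B closes in step 8 and is aromatized in step 10.

Key step: step 8

Remark: Ar = 6-(methoxymethoxy)-7-(3-methylbut-2-en-1-yl)-1-benzofuran-2-yl; prenyl = 3-methylbut-2-en-1-yl. Dione 16 is meso and 17–19 are racemic (descriptors show relative configuration only); 7 and 15 are diastereomer mixtures; the target has no stereocentre.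

**Step 1**
Reactants: 1 2,4-dihydroxybenzaldehyde; 2 prenyl bromide (1-bromo-3-methylbut-2-ene)
Product: 3 2,4-dihydroxy-3-prenylbenzaldehyde
Conditions: KOH (aq., 10%), 0 °C to rt
Reagents that add atoms: none
Why: Direct C-alkylation of the resorcinolate in water should favour C3, the carbon between the two oxygens; the 5-prenyl and O-prenyl isomers are removed by chromatography, which is tolerable for a first step on cheap materials.

**Step 2**
Reactants: 3 2,4-dihydroxy-3-prenylbenzaldehyde
Product: 4 2-hydroxy-4-(methoxymethoxy)-3-prenylbenzaldehyde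
Conditions: MOMCl (1.1 equiv), K2CO3, acetone, rt
Reagents that add atoms: chloromethyl methyl ether, COCCl
Why: Williamson-type O-alkylation selective for the 4-OH, because the 2-OH is tied up in a hydrogen bond to the formyl group and is less nucleophilic.

**Step 3**
Reactants: 4 2-hydroxy-4-(methoxymethoxy)-3-prenylbenzaldehyde; 5 methyl bromoacetate
Product: 8 methyl 6-(methoxymethoxy)-7-prenylbenzofuran-2-carboxylate, via aryloxyacetate 6 (not isolated), via hydroxydihydrobenzofuran 7 (not isolated)
Conditions: K2CO3, DMF, 90 °C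
Reagents that add atoms: none
Why: Rap–Stoermer-type condensation: O-alkylation of the salicylaldehyde, intramolecular aldol addition of the ester enolate to the formyl group and dehydration to the aromatic furan, which removes the two transient stereocentres of 7.

**Step 4**
Reactants: 8 methyl 6-(methoxymethoxy)-7-prenylbenzofuran-2-carboxylate
Product: 9 [6-(methoxymethoxy)-7-prenylbenzofuran-2-yl]methanol
Conditions: i-Bu2AlH (2.5 equiv), CH2Cl2, −78 to 0 °C; aq. potassium sodium tartrate
Reagents that add atoms: none
Why: Hydride reduction of the ester to the primary alcohol; the MOM acetal, the prenyl alkene and the benzofuran are inert to i-Bu2AlH at this temperature.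

**Step 5**
Reactants: 9 [6-(methoxymethoxy)-7-prenylbenzofuran-2-yl]methanol
Product: 10 6-(methoxymethoxy)-7-prenylbenzofuran-2-carbaldehyde
Conditions: MnO2 (activated, excess), CH2Cl2, rt
Reagents that add atoms: none
Why: MnO2 oxidation is selective for the heteroaryl (benzylic-type) carbinol and should stop at the aldehyde without touching the prenyl group.

**Step 6**
Reactants: 11 trimethyl phosphonoacetate; 2 prenyl bromide
Product: 12 methyl 2-(dimethoxyphosphoryl)-5-methylhex-4-enoate (racemic)
Conditions: NaH (1.0 equiv), THF, 0 °C; then 2 (0.9 equiv), rt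
Reagents that add atoms: none
Why: SN2 alkylation of the stabilized phosphonoacetate anion by a primary allylic bromide; a slight excess of 11 limits dialkylation.

**Step 7**
Reactants: 10 6-(methoxymethoxy)-7-prenylbenzofuran-2-carbaldehyde; 12 methyl 2-(dimethoxyphosphoryl)-5-methylhex-4-enoate
Product: 13 methyl (E)-2-(Ar-methylidene)-5-methylhex-4-enoate
Conditions: NaH, THF, 0 °C; then 10, 0 °C to rt
Reagents that add atoms: none
Why: Horner–Wadsworth–Emmons olefination of an aromatic aldehyde with an α-alkyl phosphonoacetate should give mainly the trisubstituted enoate with the aryl group trans to the ester (E); any Z isomer can be carried on, since both geometries converge in step 8.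

**Step 8**
Reactants: 13 methyl (E)-2-(Ar-methylidene)-5-methylhex-4-enoate; 14 6-methylhept-5-en-2-one
Product: 16 all-trans 5-Ar-4,6-diprenylcyclohexane-1,3-dione (meso diketo form), via keto ester 15 (not isolated)
Conditions: 14 (3 equiv), KOt-Bu (2.5 equiv), THF/t-BuOH, 0 to 50 °C; aq. HCl to pH 3
Reagents that add atoms: none
Why: KOt-Bu equilibrates the enolates of 14, and the more substituted C3 enolate adds reversibly to the β-carbon of 13 (bond C1'–C6') to give 15 as its enolate; after proton transfer the methyl-side ketone enolate attacks the ester carbonyl and expels methoxide (bond C3'–C4'), and irreversible deprotonation of the 1,3-dione pulls the sequence forward. The closest known reaction type is the consecutive Michael–Claisen [3+3] synthesis of cyclohexane-1,3-diones from substituted acetones and enoates, applied here to a more hindered α-alkyl-β-heteroaryl acceptor, hence the excess of 14 and gentle heating. Ring B closes by a 6-(enolexo)-exo-trig acylation. The centres at C4 and C6 are α to the carbonyl groups and epimerize through the enolates until both prenyl groups are equatorial and trans to the C5 aryl group, so thermodynamic control should give the all-trans meso dione, and all three centres vanish on aromatization in any case. The step needs regioselectivity between the two α-carbons of 14 (internal carbon for the Michael step, methyl carbon for the Claisen step) and 1,4- over 1,2-attack on 13; reversible enolate formation and Michael addition, together with faster ring closure through the unhindered methyl enolate and a hindered conjugated ester that resists intermolecular acylation, should drain the equilibria through the desired adduct.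

**Step 9**
Reactants: 16 all-trans 5-Ar-4,6-diprenylcyclohexane-1,3-dione
Product: 18 trans-5-Ar-4,6-diprenyl-1,3-bis(trimethylsilyloxy)cyclohexa-1,3-diene (racemic), via monosilyl enol ether 17 (not isolated)
Conditions: LiN(i-Pr)2 (1.1 equiv), THF, −78 °C, then TMSCl, to 0 °C; recool to −78 °C, LiN(i-Pr)2 (1.3 equiv), then TMSCl; pentane, filtration
Reagents that add atoms: chlorotrimethylsilane, C[Si](C)(C)Cl
Why: O-silylation of the dionate gives the vinylogous silyl ester 17, and kinetic α'-deprotonation followed by a second O-silylation gives the 1,3-bis(silyloxy)-1,3-diene (standard silyl dienol ether formation); because 16 is meso either carbonyl gives the same racemate, and the two remaining centres stay trans.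

**Step 10**
Reactants: 18 trans-5-Ar-4,6-diprenyl-1,3-bis(trimethylsilyloxy)cyclohexa-1,3-diene
Product: 21 5-Ar-4,6-diprenylbenzene-1,3-diol, via silyloxy dienone 19 (not isolated), via monosilyl ether 20 (not isolated)
Conditions: Pd(OAc)2 (1.1 equiv), MeCN, rt; then K2CO3 (cat.), MeOH, 0 °C
Reagents that add atoms: none
Why: Saegusa–Ito oxidation: divalent palladium attacks the terminal, prenyl-bearing diene carbon from the face anti to the neighbouring aryl group with loss of TMSOAc, which places Pd syn to the adjacent ring C–H, and β-hydride elimination gives dienone 19, which tautomerizes to phenol 20; mild methanolysis removes the remaining aryl silyl ether, and the last two stereocentres are erased.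

**Step 11**
Reactants: 21 5-Ar-4,6-diprenylbenzene-1,3-diol
Product: 22 5-[6-hydroxy-7-prenylbenzofuran-2-yl]-4,6-diprenylbenzene-1,3-diol (target)
Conditions: HCl (3 M aq.), MeOH, rt to 40 °C; NaHCO3 quench at full conversion
Reagents that add atoms: none
Why: Acid-catalysed acetal exchange of the aryl MOM ether with methanol (MOM deprotection); dilute acid and short contact are chosen so that the ortho-prenyl phenol units do not cyclize to chromans.

**Compound list**

1 | 2,4-dihydroxybenzaldehyde | O=Cc1ccc(O)cc1O | starting material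
2 | prenyl bromide (1-bromo-3-methylbut-2-ene) | CC(C)=CCBr | starting material
3 | 2,4-dihydroxy-3-(3-methylbut-2-en-1-yl)benzaldehyde | O=Cc1ccc(O)c(CC=C(C)C)c1O | intermediate
4 | 2-hydroxy-4-(methoxymethoxy)-3-(3-methylbut-2-en-1-yl)benzaldehyde | O=Cc1ccc(OCOC)c(CC=C(C)C)c1O | intermediate
5 | methyl bromoacetate | COC(=O)CBr | starting material
6 | methyl 2-[6-formyl-3-(methoxymethoxy)-2-(3-methylbut-2-en-1-yl)phenoxy]acetate (formed in the flask, step 3) | COC(=O)COc1c(C=O)ccc(OCOC)c1CC=C(C)C | intermediate
7 | methyl 3-hydroxy-6-(methoxymethoxy)-7-(3-methylbut-2-en-1-yl)-2,3-dihydrobenzofuran-2-carboxylate (diastereomer mixture, formed in the flask, step 3) | COC(=O)C1Oc2c(CC=C(C)C)c(OCOC)ccc2C1O | intermediate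
8 | methyl 6-(methoxymethoxy)-7-(3-methylbut-2-en-1-yl)benzofuran-2-carboxylate | COC(=O)c1cc2ccc(OCOC)c(CC=C(C)C)c2o1 | intermediate
9 | [6-(methoxymethoxy)-7-(3-methylbut-2-en-1-yl)benzofuran-2-yl]methanol | OCc1cc2ccc(OCOC)c(CC=C(C)C)c2o1 | intermediate
10 | 6-(methoxymethoxy)-7-(3-methylbut-2-en-1-yl)benzofuran-2-carbaldehyde | O=Cc1cc2ccc(OCOC)c(CC=C(C)C)c2o1 | intermediate
11 | trimethyl phosphonoacetate | COC(=O)CP(=O)(OC)OC | starting material
12 | methyl 2-(dimethoxyphosphoryl)-5-methylhex-4-enoate (racemic) | COC(=O)C(CC=C(C)C)P(=O)(OC)OC | intermediate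
13 | methyl (E)-2-{[6-(methoxymethoxy)-7-(3-methylbut-2-en-1-yl)benzofuran-2-yl]methylidene}-5-methylhex-4-enoate | COC(=O)/C(CC=C(C)C)=C/c1cc2ccc(OCOC)c(CC=C(C)C)c2o1 | intermediate
14 | 6-methylhept-5-en-2-one | CC(=O)CCC=C(C)C | starting material
15 | methyl 4-acetyl-3-[6-(methoxymethoxy)-7-(3-methylbut-2-en-1-yl)benzofuran-2-yl]-7-methyl-2-(3-methylbut-2-en-1-yl)oct-6-enoate (diastereomer mixture, formed in the flask, step 8) | COC(=O)C(CC=C(C)C)C(c1cc2ccc(OCOC)c(CC=C(C)C)c2o1)C(CC=C(C)C)C(C)=O | intermediate
16 | all-trans 5-[6-(methoxymethoxy)-7-(3-methylbut-2-en-1-yl)benzofuran-2-yl]-4,6-bis(3-methylbut-2-en-1-yl)cyclohexane-1,3-dione (meso, diketo form) | O=C1CC(=O)[C@H](CC=C(C)C)[C@@H](c2cc3ccc(OCOC)c(CC=C(C)C)c3o2)[C@@H]1CC=C(C)C | intermediate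
17 | all-trans 5-Ar-4,6-bis(3-methylbut-2-en-1-yl)-3-(trimethylsilyloxy)cyclohex-2-en-1-one (racemic, formed in the flask, step 9) | O=C1C=C(O[Si](C)(C)C)[C@H](CC=C(C)C)[C@@H](c2cc3ccc(OCOC)c(CC=C(C)C)c3o2)[C@@H]1CC=C(C)C | intermediate
18 | trans-5-Ar-4,6-bis(3-methylbut-2-en-1-yl)-1,3-bis(trimethylsilyloxy)cyclohexa-1,3-diene (racemic) | C[Si](C)(C)OC1=CC(O[Si](C)(C)C)=C(CC=C(C)C)[C@@H](c2cc3ccc(OCOC)c(CC=C(C)C)c3o2)[C@@H]1CC=C(C)C | intermediate
19 | 3-Ar-2,4-bis(3-methylbut-2-en-1-yl)-5-(trimethylsilyloxy)cyclohexa-2,5-dien-1-one (racemic, formed in the flask, step 10) | CC(C)=CCC1C(O[Si](C)(C)C)=CC(=O)C(CC=C(C)C)=C1c1cc2ccc(OCOC)c(CC=C(C)C)c2o1 | intermediate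
20 | 3-Ar-2,4-bis(3-methylbut-2-en-1-yl)-5-(trimethylsilyloxy)phenol (formed in the flask, step 10) | CC(C)=CCc1c(O)cc(O[Si](C)(C)C)c(CC=C(C)C)c1-c1cc2ccc(OCOC)c(CC=C(C)C)c2o1 | intermediate
21 | 5-[6-(methoxymethoxy)-7-(3-methylbut-2-en-1-yl)benzofuran-2-yl]-4,6-bis(3-methylbut-2-en-1-yl)benzene-1,3-diol | CC(C)=CCc1c(O)cc(O)c(CC=C(C)C)c1-c1cc2ccc(OCOC)c(CC=C(C)C)c2o1 | intermediate
22 | 5-[6-hydroxy-7-(3-methylbut-2-en-1-yl)benzofuran-2-yl]-4,6-bis(3-methylbut-2-en-1-yl)benzene-1,3-diol | CC(C)=CCc1c(O)cc(O)c(CC=C(C)C)c1-c1cc2ccc(O)c(CC=C(C)C)c2o1 | target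

**Totals**

Total step count: 11. Longest linear sequence: 10 steps (steps 1–5 and 7–11; step 6 is a one-step side branch).

**Steps most likely to fail**

1. Step 8. Conjugate addition of a secondary enolate carbon to the trisubstituted enoate may not compete with retro-Michael reaction. The methyl-side enolate may instead acylate at the ester carbonyl to give an acyclic diketonate that cannot close. Michael addition through the methyl carbon would lead to the regioisomeric 2,4-diprenyl dione.
 Fallback, setting out from aldehyde 10 and returning at 15 and then 16: commercial dimethyl (2-oxopropyl)phosphonate is alkylated with 2 (NaH, THF) to dimethyl (6-methyl-2-oxohept-5-en-3-yl)phosphonate F1. Its Horner–Wadsworth–Emmons reaction with 10 (NaH, THF) gives the enone (E)-3-(Ar-methylidene)-6-methylhept-5-en-2-one F2. Johnson–Claisen rearrangement of 2-methylbut-3-en-2-ol with trimethyl orthoacetate (cat. EtCO2H, 120 °C) gives methyl 5-methylhex-4-enoate F3. F3 is converted (LiN(i-Pr)2, TMSCl, THF, −78 °C) into its ketene silyl acetal, [(1-methoxy-5-methylhexa-1,4-dien-1-yl)oxy]trimethylsilane F4. Mukaiyama–Michael addition of F4 to F2 (Sc(OTf)3 cat., CH2Cl2, −78 °C; aqueous work-up) forms the same ring bond on a Lewis-acid-activated enone with a regiodefined nucleophile and gives keto ester 15, now isolated. KOt-Bu in THF then only has to effect the Claisen closure and epimerization to 16.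

2. Step 10. Palladation may occur at the central diene carbon, at a prenyl alkene or at benzofuran C3. The acetic acid formed may protodesilylate 18 back to 16 before dehydrogenation.
 Fallback, setting out from dione 16 and returning at 21: TBSCl and imidazole in CH2Cl2 give the vinylogous silyl ester all-trans 5-Ar-4,6-diprenyl-3-(tert-butyldimethylsilyloxy)cyclohex-2-en-1-one F5. α'-Deprotonation (LiN(i-Pr)2, THF, −78 °C) and treatment of the lithium enolate with N-tert-butylbenzenesulfinimidoyl chloride (Mukaiyama dehydrogenation) introduce the ring double bond without a transition metal. Elimination in either direction, into the ring or toward the prenyl CH2, should end in the same arene after base-mediated tautomerization, giving 3-Ar-2,4-diprenyl-5-(tert-butyldimethylsilyloxy)phenol F6. Bu4NF/AcOH in THF removes the silyl group to give 21.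

3. Step 11. Acid-catalysed addition of a phenol oxygen to its ortho-prenyl alkene (chroman formation) may compete with acetal cleavage.
 Fallback, setting out from 21 and returning at 22: TMSOTf (excess) and 2,2'-bipyridyl in MeCN at 0 °C exchange the aryl MOM ether for an aryl TMS ether under aprotic conditions, silylating the two free phenols as well, to give the tris(trimethylsilyl) ether of the target F7. Stirring with water or K2CO3/MeOH then releases 22 without any Brønsted acid.

**Further compounds**

F1 | step 8 | dimethyl (6-methyl-2-oxohept-5-en-3-yl)phosphonate | CC(=O)C(CC=C(C)C)P(=O)(OC)OC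
F2 | step 8 | (E)-3-{[6-(methoxymethoxy)-7-(3-methylbut-2-en-1-yl)benzofuran-2-yl]methylidene}-6-methylhept-5-en-2-one | CC(=O)/C(CC=C(C)C)=C/c1cc2ccc(OCOC)c(CC=C(C)C)c2o1
F3 | step 8 | methyl 5-methylhex-4-enoate | COC(=O)CCC=C(C)C
F4 | step 8 | [(1-methoxy-5-methylhexa-1,4-dien-1-yl)oxy]trimethylsilane | COC(O[Si](C)(C)C)=CCC=C(C)C
F5 | step 10 | all-trans 5-Ar-4,6-bis(3-methylbut-2-en-1-yl)-3-(tert-butyldimethylsilyloxy)cyclohex-2-en-1-one (racemic) | O=C1C=C(O[Si](C)(C)C(C)(C)C)[C@H](CC=C(C)C)[C@@H](c2cc3ccc(OCOC)c(CC=C(C)C)c3o2)[C@@H]1CC=C(C)C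
F6 | step 10 | 3-Ar-2,4-bis(3-methylbut-2-en-1-yl)-5-(tert-butyldimethylsilyloxy)phenol | CC(C)=CCc1c(O)cc(O[Si](C)(C)C(C)(C)C)c(CC=C(C)C)c1-c1cc2ccc(OCOC)c(CC=C(C)C)c2o1
F7 | step 11 | tris(trimethylsilyl) ether of the target | CC(C)=CCc1c(O[Si](C)(C)C)cc(O[Si](C)(C)C)c(CC=C(C)C)c1-c1cc2ccc(O[Si](C)(C)C)c(CC=C(C)C)c2o1
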